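**Retrosynthetic overview**
1. The target is a 5,7,2',4'-tetrahydroxy-5'-methoxyisoflavone with a 3-hydroxy-3-methylbutyl chain at C3'. It is unmasked last by desilylation and hydrogenolysis of four benzyl ethers.
2. Ring C is cut at O1–C8a and C4–C4a. Ring A arrives as 3,5-bis(benzyloxy)benzyne, and O1–C2–C3(ring B)–C4 as the Z-enol of a methyl α-formyl-arylacetate. The strategy rests on the C5 oxygen of ring A lying ortho to C4a: it polarises the aryne so that the enol oxygen bonds to C8a and the carbanion appears at C4a, beside the ester.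
3. Aryne precursor: 3,5-bis(benzyloxy)phenol by ortho-bromination, O-silylation, then bromine–lithium exchange, retro-Brook shift and triflation.
4. Ring B: 2-bromoisovanillin, whose bromine marks C3' and whose formyl-bearing carbon becomes the oxygenated C2' (Baeyer–Villiger). The side chain comes from aryllithium opening of 2,2-dimethyloxetane, followed by bromination at C1', Pd coupling to the arylacetate and Claisen formylation.
5. Rings A and B are bought as benzenes; ring C is the only ring formed, in step 12.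

Key step: step 12

Remark: 2-bromo-3-hydroxy-4-methoxybenzaldehyde (7) is taken as a purchased material (otherwise one bromination of isovanillin, Br2/NaOAc/AcOH), and enol ester 20 is drawn as its hydrogen-bonded Z-enol although it equilibrates with the aldehyde tautomer.

**Route**

Step 1
Reactants: 1 3,5-bis(benzyloxy)phenol
Product: 2 3,5-bis(benzyloxy)-2-bromophenol
Conditions: NBS (1.0 equiv), CH2Cl2, −78 °C to rt
Reagents that add atoms: N-bromosuccinimide, O=C1CCC(=O)N1Br
Why: Electrophilic aromatic bromination of an activated phenol, which in CH2Cl2 at low temperature should go ortho to the free hydroxyl (hydrogen-bonded delivery of NBS), the para position being flanked by two benzyloxy groups.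

Step 2
Reactants: 2 3,5-bis(benzyloxy)-2-bromophenol
Product: 3 [3,5-bis(benzyloxy)-2-bromophenoxy]trimethylsilane
Conditions: HMDS, THF, 70 °C; volatiles removed
Reagents that add atoms: hexamethyldisilazane, C[Si](C)(C)N[Si](C)(C)C
Why: O-silylation of a phenol with HMDS, driven by loss of ammonia, gives the aryl silyl ether needed for the silyl shift.

Step 3
Reactants: 3 [3,5-bis(benzyloxy)-2-bromophenoxy]trimethylsilane
Product: 6 3,5-bis(benzyloxy)-2-(trimethylsilyl)phenyl trifluoromethanesulfonate, via aryllithium 4 (not isolated), via lithium 2-silylphenoxide 5 (not isolated)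
Conditions: n-BuLi, THF, −100 to −78 °C; then Tf2O, −100 °C to rt
Reagents that add atoms: trifluoromethanesulfonic anhydride, O=S(=O)(OS(=O)(=O)C(F)(F)F)C(F)(F)F
Why: Bromine–lithium exchange outruns benzylic deprotonation at this temperature, the aryllithium undergoes the 1,3 O-to-C silyl migration (retro-Brook rearrangement) to the phenoxide, and O-triflation gives the ortho-silylaryl triflate.

Step 4
Reactants: 7 2-bromo-3-hydroxy-4-methoxybenzaldehyde
Product: 8 3-(benzyloxy)-2-bromo-4-methoxybenzaldehyde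
Conditions: BnBr, K2CO3, DMF, rt
Reagents that add atoms: benzyl bromide, BrCc1ccccc1
Why: Williamson ether synthesis on the phenoxide; the aldehyde and aryl bromide are inert.

Step 5
Reactants: 8 3-(benzyloxy)-2-bromo-4-methoxybenzaldehyde
Product: 10 3-(benzyloxy)-2-bromo-4-methoxyphenol, via aryl formate 9 (not isolated)
Conditions: mCPBA, CH2Cl2, rt to 40 °C; then K2CO3 (cat.), MeOH, rt
Reagents that add atoms: 3-chloroperoxybenzoic acid, OOC(=O)c1cccc(Cl)c1
Why: Baeyer–Villiger (Dakin-type) oxidation in which the electron-rich, para-methoxy, ortho-substituted aryl group migrates in preference to hydride, followed by mild methanolysis of the aryl formate.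

Step 6
Reactants: 10 3-(benzyloxy)-2-bromo-4-methoxyphenol
Product: 11 1,3-bis(benzyloxy)-2-bromo-4-methoxybenzene
Conditions: BnBr, K2CO3, DMF, 60 °C
Reagents that add atoms: benzyl bromide, BrCc1ccccc1
Why: Williamson ether synthesis; it leaves the bromine between the two benzyloxy groups, at the future C3'.

Step 7
Reactants: 11 1,3-bis(benzyloxy)-2-bromo-4-methoxybenzene; 12 2,2-dimethyloxetane
Product: 14 4-[2,6-bis(benzyloxy)-3-methoxyphenyl]-2-methylbutan-2-ol, via aryllithium 13 (not isolated)
Conditions: n-BuLi, THF, −78 °C; then 12 (2 equiv), BF3·OEt2, −78 °C; aq. NaHCO3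
Reagents that add atoms: none
Why: Bromine–lithium exchange at −78 °C is faster than benzylic deprotonation, and the aryllithium opens the BF3-activated oxetane by SN2 attack at its unsubstituted CH2 carbon (Lewis-acid-assisted oxetane opening by an organolithium), giving the tertiary alcohol.

Step 8
Reactants: 14 4-[2,6-bis(benzyloxy)-3-methoxyphenyl]-2-methylbutan-2-ol
Product: 15 {[4-(2,6-bis(benzyloxy)-3-methoxyphenyl)-2-methylbutan-2-yl]oxy}triethylsilane
Conditions: TESOTf, 2,6-lutidine, CH2Cl2, −78 to 0 °C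
Reagents that add atoms: triethylsilyl trifluoromethanesulfonate, CC[Si](CC)(CC)OS(=O)(=O)C(F)(F)F
Why: Silylation of a tertiary alcohol with a silyl triflate and a hindered pyridine base.

Step 9
Reactants: 15 {[4-(2,6-bis(benzyloxy)-3-methoxyphenyl)-2-methylbutan-2-yl]oxy}triethylsilane
Product: 16 {[4-(2,6-bis(benzyloxy)-3-bromo-5-methoxyphenyl)-2-methylbutan-2-yl]oxy}triethylsilane
Conditions: NBS, MeCN, 0 °C
Reagents that add atoms: N-bromosuccinimide, O=C1CCC(=O)N1Br
Why: Electrophilic aromatic bromination should go to C1', which is ortho to the C2' benzyloxy group and para to the C4' benzyloxy group, whereas the other open position has only an ortho methoxy and a para alkyl group.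

Step 10
Reactants: 16 {[4-(2,6-bis(benzyloxy)-3-bromo-5-methoxyphenyl)-2-methylbutan-2-yl]oxy}triethylsilane
Product: 17 methyl 2-{2,4-bis(benzyloxy)-5-methoxy-3-[3-methyl-3-(triethylsilyloxy)butyl]phenyl}acetate
Conditions: BrZnCH2CO2Me (from BrCH2CO2Me, Zn, THF), Pd(dba)2 (cat.), P(t-Bu)3 (cat.), THF, rt to 50 °C
Reagents that add atoms: methyl bromoacetate, COC(=O)CBr, used as its zinc reagent bromo(2-methoxy-2-oxoethyl)zinc, COC(=O)C[Zn]Br
Why: Palladium-catalysed cross-coupling of an aryl bromide with a zinc ester enolate (Reformatsky reagent, Negishi-type α-arylation), which tolerates silyl and benzyl ethers.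

Step 11
Reactants: 17 methyl 2-{2,4-bis(benzyloxy)-5-methoxy-3-[3-methyl-3-(triethylsilyloxy)butyl]phenyl}acetate; 18 methyl formate
Product: 20 methyl (Z)-2-{2,4-bis(benzyloxy)-5-methoxy-3-[3-methyl-3-(triethylsilyloxy)butyl]phenyl}-3-hydroxyprop-2-enoate, via sodium enolate 19 (not isolated)
Conditions: NaH, 18 (excess), THF, 0 °C to rt; then AcOH, 0 °C
Reagents that add atoms: none
Why: Crossed Claisen condensation of the arylacetate enolate with non-enolisable methyl formate, driven by formation of the stabilised sodium enolate, with mild acidification giving the hydrogen-bonded Z-enol.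

Step 12
Reactants: 6 3,5-bis(benzyloxy)-2-(trimethylsilyl)phenyl trifluoromethanesulfonate; 20 methyl (Z)-2-{2,4-bis(benzyloxy)-5-methoxy-3-[3-methyl-3-(triethylsilyloxy)butyl]phenyl}-3-hydroxyprop-2-enoate
Product: 22 5,7-bis(benzyloxy)-3-{2,4-bis(benzyloxy)-5-methoxy-3-[3-methyl-3-(triethylsilyloxy)butyl]phenyl}-4H-chromen-4-one, via 3,5-bis(benzyloxy)benzyne 21 (not isolated)
Conditions: 6 (1.5 equiv), CsF (4 equiv), THF, 65 °C
Reagents that add atoms: none
Why: Proposed new method: fluoride removes the silyl group of 6 and triflate departs to give benzyne 21; the caesium enolate of 20 adds through its formyl-derived oxygen to the aryne carbon remote from the neighbouring benzyloxy group (future C8a), and the aryl anion left at the future C4a attacks the cis methyl ester and expels methoxide, forming O1–C8a and C4–C4a. The closest known reaction type is the CsF-mediated annulation of arynes with methyl salicylates to xanthones (phenoxide addition, then acyl capture); here the enol oxygen of an α-formyl ester takes the place of the phenoxide. Ring C closes by a 6-exo-trig acyl substitution at the ester carbonyl, and no stereocentre is formed. The step needs attack at C8a and not C4a, which the inductive effect and ring distortion of the benzyloxy group next to the aryne bond should secure by placing the negative charge ortho to that C–O bond. It also needs O- and not C-arylation from the Z-enolate, which the fully substituted, aryl-shielded α-carbon and caesium chelation between enolate oxygen and ester carbonyl should favour. THF is chosen over acetonitrile so that the aryl anion cyclises before it is protonated.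

Step 13
Reactants: 22 5,7-bis(benzyloxy)-3-{2,4-bis(benzyloxy)-5-methoxy-3-[3-methyl-3-(triethylsilyloxy)butyl]phenyl}-4H-chromen-4-one
Product: 23 5,7-bis(benzyloxy)-3-[2,4-bis(benzyloxy)-3-(3-hydroxy-3-methylbutyl)-5-methoxyphenyl]-4H-chromen-4-one
Conditions: TBAF, AcOH, THF, rt
Reagents that add atoms: none
Why: Fluoride-mediated cleavage of the tertiary triethylsilyl ether, buffered with acetic acid so that the base-sensitive pyranone ring is not opened.

Step 14
Reactants: 23 5,7-bis(benzyloxy)-3-[2,4-bis(benzyloxy)-3-(3-hydroxy-3-methylbutyl)-5-methoxyphenyl]-4H-chromen-4-one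
Product: 24 3-[2,4-dihydroxy-3-(3-hydroxy-3-methylbutyl)-5-methoxyphenyl]-5,7-dihydroxy-4H-chromen-4-one
Conditions: H2 (1 atm), Pd/C, EtOAc/MeOH, rt; stopped once the benzyl ethers are consumed
Reagents that add atoms: none
Why: Catalytic hydrogenolysis of the four aryl benzyl ethers under neutral conditions, which avoids acid that would close the tertiary alcohol onto a neighbouring phenol as a chroman.

**Compound list**
1 | 3,5-bis(benzyloxy)phenol | Oc1cc(OCc2ccccc2)cc(OCc2ccccc2)c1 | starting material
2 | 3,5-bis(benzyloxy)-2-bromophenol | Oc1cc(OCc2ccccc2)cc(OCc2ccccc2)c1Br | intermediate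
3 | [3,5-bis(benzyloxy)-2-bromophenoxy]trimethylsilane | C[Si](C)(C)Oc1cc(OCc2ccccc2)cc(OCc2ccccc2)c1Br | intermediate
4 | [2,4-bis(benzyloxy)-6-(trimethylsilyloxy)phenyl]lithium | C[Si](C)(C)Oc1cc(OCc2ccccc2)cc(OCc2ccccc2)c1[Li] | intermediate
5 | lithium 3,5-bis(benzyloxy)-2-(trimethylsilyl)phenolate | [Li+].[O-]c1cc(OCc2ccccc2)cc(OCc2ccccc2)c1[Si](C)(C)C | intermediate
6 | 3,5-bis(benzyloxy)-2-(trimethylsilyl)phenyl trifluoromethanesulfonate | C[Si](C)(C)c1c(OS(=O)(=O)C(F)(F)F)cc(OCc2ccccc2)cc1OCc1ccccc1 | intermediate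
7 | 2-bromo-3-hydroxy-4-methoxybenzaldehyde | COc1ccc(C=O)c(Br)c1O | starting material
8 | 3-(benzyloxy)-2-bromo-4-methoxybenzaldehyde | COc1ccc(C=O)c(Br)c1OCc1ccccc1 | intermediate
9 | 3-(benzyloxy)-2-bromo-4-methoxyphenyl formate | COc1ccc(OC=O)c(Br)c1OCc1ccccc1 | intermediate
10 | 3-(benzyloxy)-2-bromo-4-methoxyphenol | COc1ccc(O)c(Br)c1OCc1ccccc1 | intermediate
11 | 1,3-bis(benzyloxy)-2-bromo-4-methoxybenzene | COc1ccc(OCc2ccccc2)c(Br)c1OCc1ccccc1 | intermediate
12 | 2,2-dimethyloxetane | CC1(C)CCO1 | starting material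
13 | [2,6-bis(benzyloxy)-3-methoxyphenyl]lithium | COc1ccc(OCc2ccccc2)c([Li])c1OCc1ccccc1 | intermediate
14 | 4-[2,6-bis(benzyloxy)-3-methoxyphenyl]-2-methylbutan-2-ol | COc1ccc(OCc2ccccc2)c(CCC(C)(C)O)c1OCc1ccccc1 | intermediate
15 | {[4-(2,6-bis(benzyloxy)-3-methoxyphenyl)-2-methylbutan-2-yl]oxy}triethylsilane | COc1ccc(OCc2ccccc2)c(CCC(C)(C)O[Si](CC)(CC)CC)c1OCc1ccccc1 | intermediate
16 | {[4-(2,6-bis(benzyloxy)-3-bromo-5-methoxyphenyl)-2-methylbutan-2-yl]oxy}triethylsilane | COc1cc(Br)c(OCc2ccccc2)c(CCC(C)(C)O[Si](CC)(CC)CC)c1OCc1ccccc1 | intermediate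
17 | methyl 2-{2,4-bis(benzyloxy)-5-methoxy-3-[3-methyl-3-(triethylsilyloxy)butyl]phenyl}acetate | COC(=O)Cc1cc(OC)c(OCc2ccccc2)c(CCC(C)(C)O[Si](CC)(CC)CC)c1OCc1ccccc1 | intermediate
18 | methyl formate | COC=O | starting material
19 | sodium (Z)-2-{2,4-bis(benzyloxy)-5-methoxy-3-[3-methyl-3-(triethylsilyloxy)butyl]phenyl}-3-methoxy-3-oxoprop-1-en-1-olate | [Na+].COC(=O)/C(=C\[O-])c1cc(OC)c(OCc2ccccc2)c(CCC(C)(C)O[Si](CC)(CC)CC)c1OCc1ccccc1 | intermediate
20 | methyl (Z)-2-{2,4-bis(benzyloxy)-5-methoxy-3-[3-methyl-3-(triethylsilyloxy)butyl]phenyl}-3-hydroxyprop-2-enoate | COC(=O)/C(=C\O)c1cc(OC)c(OCc2ccccc2)c(CCC(C)(C)O[Si](CC)(CC)CC)c1OCc1ccccc1 | intermediate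
21 | 3,5-bis(benzyloxy)benzyne (3,5-bis(benzyloxy)-1,2-didehydrobenzene) | C1(OCc2ccccc2)=CC(OCc3ccccc3)=CC#C1 | intermediate
22 | 5,7-bis(benzyloxy)-3-{2,4-bis(benzyloxy)-5-methoxy-3-[3-methyl-3-(triethylsilyloxy)butyl]phenyl}-4H-chromen-4-one | O=c1c(-c2cc(OC)c(OCc3ccccc3)c(CCC(C)(C)O[Si](CC)(CC)CC)c2OCc2ccccc2)coc2cc(OCc3ccccc3)cc(OCc3ccccc3)c12 | intermediate
23 | 5,7-bis(benzyloxy)-3-[2,4-bis(benzyloxy)-3-(3-hydroxy-3-methylbutyl)-5-methoxyphenyl]-4H-chromen-4-one | O=c1c(-c2cc(OC)c(OCc3ccccc3)c(CCC(C)(C)O)c2OCc2ccccc2)coc2cc(OCc3ccccc3)cc(OCc3ccccc3)c12 | intermediate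
24 | 3-[2,4-dihydroxy-3-(3-hydroxy-3-methylbutyl)-5-methoxyphenyl]-5,7-dihydroxy-4H-chromen-4-one | COc1cc(-c2coc3cc(O)cc(O)c3c2=O)c(O)c(CCC(C)(C)O)c1O | target

**Step count**
Total: 14 steps. Longest linear sequence: 11 steps (steps 4 to 14, from 7); the aryne precursor (steps 1 to 3) joins at step 12.

**Steps most likely to fail**

Step 12 (the step carrying the new method). The enolate may arylate at carbon (leading to C–C insertion), the aryl anion may be protonated before it reaches the ester, or the enolate may react from the geometry that cannot close. In each case ring C would not form. The fallback uses known Suzuki–Miyaura isoflavone chemistry, sets out from bromide 16 and returns at 22. Bromine–lithium exchange on 16 (n-BuLi, THF, −78 °C) and trapping with 2-isopropoxy-4,4,5,5-tetramethyl-1,3,2-dioxaborolane would give 2-{2,4-bis(benzyloxy)-5-methoxy-3-[3-methyl-3-(triethylsilyloxy)butyl]phenyl}-4,4,5,5-tetramethyl-1,3,2-dioxaborolane F1. Separately, purchased 1-[2,4-bis(benzyloxy)-6-hydroxyphenyl]ethanone F2 would be condensed with N,N-dimethylformamide dimethyl acetal (95 °C) to (E)-1-[2,4-bis(benzyloxy)-6-hydroxyphenyl]-3-(dimethylamino)prop-2-en-1-one F3. Iodine in CHCl3 would then cyclise F3 to 5,7-bis(benzyloxy)-3-iodo-4H-chromen-4-one F4. Coupling of F1 with F4 (Pd(PPh3)4, K2CO3, DME/H2O, 80 °C) should give 22, and steps 13 and 14 follow unchanged.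

Step 7. The Lewis acid may ionise the gem-dimethyl oxetane at its tertiary carbon (elimination or attack at the wrong carbon), or the ortho-benzyloxy aryllithium may rearrange before it is trapped. The fallback replaces the anionic opening by a B-alkyl Suzuki–Miyaura coupling, sets out from bromide 11 and returns at 15. 2-Methylbut-3-en-2-ol would be silylated (TESCl, imidazole, DMF) to triethyl[(2-methylbut-3-en-2-yl)oxy]silane F5. Hydroboration with 9-BBN-H (THF, rt) would give 9-[3-methyl-3-(triethylsilyloxy)butyl]-9-borabicyclo[3.3.1]nonane F6. Coupling of F6 with 11 (Pd(OAc)2, SPhos, K3PO4, THF/H2O, 65 °C) should give 15 directly, so step 8 is no longer needed.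

Step 9. Site selectivity between the two open ring positions may be poor if the C4' benzyloxy group, twisted out of plane by its two neighbours, donates too weakly to C1'. The fallback fixes the position with the free phenol, sets out from phenol 10 and returns at 20. Magnesium-mediated ortho-formylation of 10 (MgCl2, Et3N, paraformaldehyde, MeCN, reflux) can only reach the single open ortho position and would give 4-(benzyloxy)-3-bromo-2-hydroxy-5-methoxybenzaldehyde F7. Benzylation (BnBr, K2CO3, DMF) would give 2,4-bis(benzyloxy)-3-bromo-5-methoxybenzaldehyde F8. Coupling of F8 with borane F6 (Pd(OAc)2, SPhos, K3PO4, THF/H2O) would give 2,4-bis(benzyloxy)-5-methoxy-3-[3-methyl-3-(triethylsilyloxy)butyl]benzaldehyde F9. Acid-catalysed homologation of F9 with methyl diazoacetate (HBF4·OEt2 cat., CH2Cl2, −78 °C; 1,2-shift of the electron-rich aryl group with loss of nitrogen) should give 20. This bypasses steps 6 to 11.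

**Further compounds**
F1 | step 12 | 2-{2,4-bis(benzyloxy)-5-methoxy-3-[3-methyl-3-(triethylsilyloxy)butyl]phenyl}-4,4,5,5-tetramethyl-1,3,2-dioxaborolane | COc1cc(B2OC(C)(C)C(C)(C)O2)c(OCc2ccccc2)c(CCC(C)(C)O[Si](CC)(CC)CC)c1OCc1ccccc1
F2 | step 12 | 1-[2,4-bis(benzyloxy)-6-hydroxyphenyl]ethanone | CC(=O)c1c(O)cc(OCc2ccccc2)cc1OCc1ccccc1
F3 | step 12 | (E)-1-[2,4-bis(benzyloxy)-6-hydroxyphenyl]-3-(dimethylamino)prop-2-en-1-one | CN(C)/C=C/C(=O)c1c(O)cc(OCc2ccccc2)cc1OCc1ccccc1
F4 | step 12 | 5,7-bis(benzyloxy)-3-iodo-4H-chromen-4-one | O=c1c(I)coc2cc(OCc3ccccc3)cc(OCc3ccccc3)c12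
F5 | step 7 | triethyl[(2-methylbut-3-en-2-yl)oxy]silane | C=CC(C)(C)O[Si](CC)(CC)CC
F6 | step 7 | 9-[3-methyl-3-(triethylsilyloxy)butyl]-9-borabicyclo[3.3.1]nonane | CC[Si](CC)(CC)OC(C)(C)CCB1C2CCCC1CCC2
F7 | step 9 | 4-(benzyloxy)-3-bromo-2-hydroxy-5-methoxybenzaldehyde | COc1cc(C=O)c(O)c(Br)c1OCc1ccccc1
F8 | step 9 | 2,4-bis(benzyloxy)-3-bromo-5-methoxybenzaldehyde | COc1cc(C=O)c(OCc2ccccc2)c(Br)c1OCc1ccccc1
F9 | step 9 | 2,4-bis(benzyloxy)-5-methoxy-3-[3-methyl-3-(triethylsilyloxy)butyl]benzaldehyde | COc1cc(C=O)c(OCc2ccccc2)c(CCC(C)(C)O[Si](CC)(CC)CC)c1OCc1ccccc1
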